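**Retrosynthetic overview**

1. The C2 formyl group is taken back to an ethyl ester (reduce, then re-oxidise), giving ethyl 5-henicosyl-1H-pyrrole-2-carboxylate.
2. The pyrrole ring, the only ring, is opened at N1–C5 and C2–C3. N1, C2 and the carbonyl carbon on C2 are a glycine unit (ethyl N-tosylglycinate). C5, C4 and C3 are the β-, α- and carbonyl carbons of (E)-tetracos-2-enal, whose β-carbon carries the C21 chain.
3. Ring formation: aza-Michael addition (N1–C5) and then intramolecular aldol addition (C2–C3) close a pyrrolidine; dehydration and loss of toluenesulfinate aromatise it without an oxidant.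
4. The enal comes from 1-docosanol by oxidation and two-carbon Wittig homologation; the glycinate from glycine ethyl ester hydrochloride and TsCl.

Key step: step 4

Remark on the chemistry: the target has no stereocentre. The three centres made in step 4 are carried as a racemic diastereomer mixture and are removed in steps 5 and 6, so compounds 9, 10 and 11 are drawn as one representative relative configuration of that mixture.

**Route**

Step 1
Reactants: 1 1-docosanol
Product: 2 docosanal
Conditions: TEMPO (2,2,6,6-tetramethylpiperidin-1-oxyl, cat.), PhI(OAc)2, CH2Cl2, 35 °C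
Reagents that add atoms: none
Why: Oxoammonium-mediated (TEMPO/PhI(OAc)2) oxidation of a primary alcohol should stop at the aldehyde in anhydrous CH2Cl2, and gentle warming keeps the waxy alcohol in solution.

Step 2
Reactants: 2 docosanal; 3 (triphenylphosphoranylidene)acetaldehyde
Product: 4 (E)-tetracos-2-enal
Conditions: toluene, 80 °C
Reagents that add atoms: (triphenylphosphoranylidene)acetaldehyde 3, O=CC=P(c1ccccc1)(c1ccccc1)c1ccccc1
Why: Wittig olefination with the stabilised formylmethylene ylide adds the two carbons that become C4 and C3 of the ring and should give the E-enal, with only a small excess of ylide so that the less electrophilic product is not homologated a second time.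

Step 3
Reactants: 5 glycine ethyl ester hydrochloride; 6 4-toluenesulfonyl chloride
Product: 7 ethyl N-tosylglycinate
Conditions: Et3N, CH2Cl2, 0 °C to rt
Reagents that add atoms: 4-toluenesulfonyl chloride 6, Cc1ccc(S(=O)(=O)Cl)cc1
Why: Sulfonamide formation from the amine freed in the flask by Et3N; a single tosyl group is expected because the sulfonamide formed is far less nucleophilic than the amine.

Step 4
Reactants: 4 (E)-tetracos-2-enal; 7 ethyl N-tosylglycinate
Product: 9 ethyl 5-henicosyl-3-hydroxy-1-tosylpyrrolidine-2-carboxylate (racemic diastereomer mixture), via aza-Michael adduct 8 (not isolated)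
Conditions: DBU, THF, 0 °C to rt
Reagents that add atoms: none
Why: DBU deprotonates the sulfonamide N–H of 7 and the nitrogen anion adds reversibly to the β-carbon of enal 4 (N1–C5 bond) to give aldehyde 8, whose glycinate α-carbon, now flanked by the ester and a tertiary sulfonamide, is deprotonated and adds to the aldehyde carbon (C2–C3 bond). The reaction type is the known base-mediated annulation of N-sulfonylglycine esters with α,β-unsaturated carbonyl compounds (Kenner pyrrole synthesis: aza-Michael addition followed by intramolecular aldol addition). The one ring is closed at carbon by a 5-(enolexo)-exo-trig aldol, a favoured mode that should draw the reversible Michael equilibrium forward. C5 is set in the Michael step and C2 and C3 in the aldol step with no controlling element beyond the cyclic transition state, so a racemic diastereomer mixture is expected, which is acceptable because steps 5 and 6 remove all three centres. The selectivity that matters is regiochemical, chain at C5 and not at C3: the secondary sulfonamide cannot condense with the aldehyde to an imine or enamine and any 1,2-adduct reverts, so only the 1,4-adduct can go on to close the ring and the aldehyde carbon must become C3. The tosyl group secures the order of events by making N–H the most acidic site for the first bond and the α-C–H acidic enough for the second.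

Step 5
Reactants: 9 ethyl 5-henicosyl-3-hydroxy-1-tosylpyrrolidine-2-carboxylate
Product: 11 ethyl 5-henicosyl-1-tosyl-2,5-dihydro-1H-pyrrole-2-carboxylate (racemic cis/trans mixture), via C3 dichlorophosphate ester 10 (not isolated)
Conditions: POCl3, pyridine, 0 °C to rt
Reagents that add atoms: none
Why: POCl3/pyridine dehydration of a secondary alcohol by E2 elimination of its dichlorophosphate; the C4 methylene offers an anti-periplanar hydrogen in every diastereomer, and any 2,3-alkene regioisomer should converge on the same pyrrole in step 6.

Step 6
Reactants: 11 ethyl 5-henicosyl-1-tosyl-2,5-dihydro-1H-pyrrole-2-carboxylate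
Product: 13 ethyl 5-henicosyl-1H-pyrrole-2-carboxylate, via 2H-pyrrole tautomer 12 (not isolated)
Conditions: DBU, THF, reflux
Reagents that add atoms: none
Why: DBU removes the acidic C2–H (α to the ester and allylic), toluenesulfinate leaves from nitrogen in a 1,2-elimination to give 2H-pyrrole 12, and tautomerisation gives the aromatic 1H-pyrrole (the aromatisation stage of the Kenner pyrrole synthesis), so no oxidant is needed and both diastereomers converge.

Step 7
Reactants: 13 ethyl 5-henicosyl-1H-pyrrole-2-carboxylate
Product: 14 (5-henicosyl-1H-pyrrol-2-yl)methanol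
Conditions: LiAlH4, THF, 0 °C; then H2O, aq. NaOH
Reagents that add atoms: none
Why: LiAlH4 reduction of an ester to the primary alcohol; keeping the temperature at 0 °C and the work-up basic should prevent loss of the oxygen through an azafulvene (over-reduction to a 2-methylpyrrole) and acid-triggered self-condensation, and the crude alcohol is taken on at once.

Step 8
Reactants: 14 (5-henicosyl-1H-pyrrol-2-yl)methanol
Product: 15 5-henicosyl-1H-pyrrole-2-carbaldehyde
Conditions: activated MnO2, CH2Cl2, rt
Reagents that add atoms: none
Why: MnO2 oxidation of an activated (pyrrol-2-yl) carbinol should stop at the aldehyde, which is stabilised as a vinylogous formamide.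

**Compound list**

1 | 1-docosanol | CCCCCCCCCCCCCCCCCCCCCCO | starting material
2 | docosanal | CCCCCCCCCCCCCCCCCCCCCC=O | intermediate
3 | (triphenylphosphoranylidene)acetaldehyde | O=CC=P(c1ccccc1)(c1ccccc1)c1ccccc1 | starting material
4 | (E)-tetracos-2-enal | CCCCCCCCCCCCCCCCCCCCC/C=C/C=O | intermediate
5 | glycine ethyl ester hydrochloride | CCOC(=O)CN.Cl | starting material
6 | 4-toluenesulfonyl chloride | Cc1ccc(S(=O)(=O)Cl)cc1 | starting material
7 | ethyl N-tosylglycinate | CCOC(=O)CNS(=O)(=O)c1ccc(C)cc1 | intermediate
8 | ethyl N-(1-oxotetracosan-3-yl)-N-tosylglycinate (racemic aza-Michael adduct) | CCCCCCCCCCCCCCCCCCCCCC(CC=O)N(CC(=O)OCC)S(=O)(=O)c1ccc(C)cc1 | intermediate (not isolated)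
9 | ethyl 5-henicosyl-3-hydroxy-1-tosylpyrrolidine-2-carboxylate (racemic diastereomer mixture; the (2S*,3S*,5S*) member drawn) | CCOC(=O)[C@@H]1[C@@H](O)C[C@H](CCCCCCCCCCCCCCCCCCCCC)N1S(=O)(=O)c1ccc(C)cc1 | intermediate
10 | ethyl 3-(dichlorophosphoryloxy)-5-henicosyl-1-tosylpyrrolidine-2-carboxylate (same mixture; same member drawn) | CCOC(=O)[C@@H]1[C@@H](OP(=O)(Cl)Cl)C[C@H](CCCCCCCCCCCCCCCCCCCCC)N1S(=O)(=O)c1ccc(C)cc1 | intermediate (not isolated)
11 | ethyl 5-henicosyl-1-tosyl-2,5-dihydro-1H-pyrrole-2-carboxylate (racemic cis/trans mixture; the (2S*,5S*) cis member drawn) | CCOC(=O)[C@@H]1C=C[C@H](CCCCCCCCCCCCCCCCCCCCC)N1S(=O)(=O)c1ccc(C)cc1 | intermediate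
12 | ethyl 2-henicosyl-2H-pyrrole-5-carboxylate (racemic) | CCOC(=O)C1=NC(CCCCCCCCCCCCCCCCCCCCC)C=C1 | intermediate (not isolated)
13 | ethyl 5-henicosyl-1H-pyrrole-2-carboxylate | CCOC(=O)c1ccc(CCCCCCCCCCCCCCCCCCCCC)[nH]1 | intermediate
14 | (5-henicosyl-1H-pyrrol-2-yl)methanol | CCCCCCCCCCCCCCCCCCCCCc1ccc(CO)[nH]1 | intermediate
15 | 5-henicosyl-1H-pyrrole-2-carbaldehyde | CCCCCCCCCCCCCCCCCCCCCc1ccc(C=O)[nH]1 | target

**Step count**

Total steps: 8. Longest linear sequence: 7 steps (steps 1, 2, 4, 5, 6, 7, 8); step 3 is a one-step side branch.

**Steps most likely to fail**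

Step 4 (key step). The γ-enolisable enal may self-condense through its dienolate under DBU, or the aza-Michael equilibrium may lie on the side of the components so that the aldol closure never starts. The fallback closes the ring at nitrogen instead. It sets out from enal 4: condensation with ethyl azidoacetate (NaOEt, EtOH, −15 °C) should give ethyl (2Z,4E)-2-azidohexacosa-2,4-dienoate F1. Loss of N2 from this dienyl azide with C–N bond formation at the diene terminus (ZnI2 cat., CH2Cl2, rt, or heating in toluene) should give the pyrrole ester directly. The fallback comes back to the route at 13, and steps 7 and 8 follow unchanged.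

Step 7. The N-metalated intermediate may expel aluminate to an azafulvene and be reduced further to the 2-methylpyrrole, or the electron-rich hydroxymethylpyrrole may oligomerise on work-up or handling. The fallback avoids any change of oxidation level at the side chain. It sets out from ester 13: saponification (NaOH, EtOH/H2O, reflux) should give 5-henicosyl-1H-pyrrole-2-carboxylic acid F2. Thermal decarboxylation (ethanolamine, 170 °C) should give 2-henicosyl-1H-pyrrole F3. Vilsmeier–Haack formylation (POCl3, DMF, ClCH2CH2Cl, 0 °C to rt; then aq. NaOAc, heat) at the only free α-position comes back to the route at target 15, bypassing 14 and step 8.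

Step 2. The unreactive formyl ylide may convert the aldehyde incompletely while the product enal is homologated a second time to the dienal, giving waxy mixtures that are hard to separate. The fallback builds the enal in three controlled operations. It sets out from docosanal 2: Horner–Wadsworth–Emmons olefination with triethyl phosphonoacetate (NaH, THF, 0 °C to rt) should give ethyl (E)-tetracos-2-enoate F4. Reduction with i-Bu2AlH (toluene, −20 °C to 0 °C) should give (E)-tetracos-2-en-1-ol F5. Allylic oxidation with activated MnO2 (CH2Cl2, rt) comes back to the route at enal 4.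

**Further compounds**

F1 | step 4 | ethyl (2Z,4E)-2-azidohexacosa-2,4-dienoate | CCCCCCCCCCCCCCCCCCCCC/C=C/C=C(\N=[N+]=[N-])C(=O)OCC
F2 | step 7 | 5-henicosyl-1H-pyrrole-2-carboxylic acid | CCCCCCCCCCCCCCCCCCCCCc1ccc(C(=O)O)[nH]1
F3 | step 7 | 2-henicosyl-1H-pyrrole | CCCCCCCCCCCCCCCCCCCCCc1ccc[nH]1
F4 | step 2 | ethyl (E)-tetracos-2-enoate | CCCCCCCCCCCCCCCCCCCCC/C=C/C(=O)OCC
F5 | step 2 | (E)-tetracos-2-en-1-ol | CCCCCCCCCCCCCCCCCCCCC/C=C/CO
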